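**Retrosynthetic overview**
1. Andibenin B (27) ⇐ oxidation of a secondary alcohol, debenzylation/desilylation and lactone dehydrogenation of cycloadduct 23; no ring is formed after the key step.
2. Key disconnection: retro-[4+2] of the cyclohexene made of the ketone carbon, the two quaternary C(CH3) carbons beside it, the bridgehead that carries the lactone CH2, and the CH=C alkene. It closes together with the cyclopentane from spiro diene 22.
3. Enabling feature: the C=C of that ring is conjugated to the butenolide C=O, so the C(CH3) bridgehead, the two alkene carbons and the CH2O-bearing bridgehead are a 2-acyl-1,3-diene held s-cis in a cyclohexadiene that is spiro-fused to the cyclohexane. The ketone carbon and its C(CH3) neighbour are a 2π unit (an enol ether) already linked through one CH2 to the ring methine next to the spiro carbon.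
4. 22 ⇐ Dieckmann closure, enol triflate and Stille hydroxymethylation/lactonisation; quaternary spiro carbon and cis side chain ⇐ Ueno–Stork cyclisation with allyl transfer; tertiary carbinol ⇐ epoxidation/E1cB opening; cyclohexane ⇐ desymmetrising aldol condensation.
5. Ring order: cyclohexane (step 2) → δ-lactone (step 4) → cyclohexadiene (step 14) → butenolide (step 15) → cyclopentane and cyclohexene of the bicyclo[2.2.2]octene (step 16). The oxirane, tetrahydrofuran ketal and bridged γ-lactone are temporary rings.

Key step: step 16

Assumption: the tertiary hydroxyl next to the spiro lactone does not translactonise under the neutral to weakly basic conditions in which it is free, as in the target itself.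

Step 1
Reactants: 1 methyl 4-acetyl-5-oxohexanoate; 2 but-3-en-2-one
Product: 3 methyl 4,4-diacetyl-7-oxooctanoate
Conditions: Et3N (10 mol%), MeCN, 25 °C
Reagents that add atoms: none
Why: Base-catalysed Michael addition of the acidic 3-substituted pentane-2,4-dione to methyl vinyl ketone; the new quaternary carbon carries two identical acetyl groups and is not yet a stereocentre.

Step 2
Reactants: 3 methyl 4,4-diacetyl-7-oxooctanoate
Product: 4 methyl 3-[(1S)-1-acetyl-2-methyl-4-oxocyclohex-2-en-1-yl]propanoate
Conditions: 9-amino-9-deoxy-epi-quinine (20 mol%), AcOH (40 mol%), PhMe, 4 Å sieves, 25 → 40 °C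
Reagents that add atoms: none
Why: Enamine-mediated intramolecular aldol condensation of Hajos–Parrish type under chiral primary-amine catalysis: the enamine of the unhindered methyl ketone attacks one of the two enantiotopic acetyl groups, which makes the quaternary carbon an (S) stereocentre (the quinine-derived amine or its quinidine-derived pseudoenantiomer is taken, whichever gives this sense), and dehydration gives the enone.

Step 3
Reactants: 4 methyl 3-[(1S)-1-acetyl-2-methyl-4-oxocyclohex-2-en-1-yl]propanoate
Product: 5 methyl 3-[(1S)-1-acetyl-4-hydroxy-2-methylcyclohex-2-en-1-yl]propanoate (both carbinol epimers)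
Conditions: NaBH4, CeCl3·7H2O, MeOH, −78 °C
Reagents that add atoms: none
Why: Luche reduction: cerium-assisted 1,2-hydride addition to the unhindered enone carbonyl should outrun attack on the neopentyl acetyl group and the ester, and the carbinol centre is a mixture that step 6 erases.

Step 4
Reactants: 5 methyl 3-[(1S)-1-acetyl-4-hydroxy-2-methylcyclohex-2-en-1-yl]propanoate
Product: 7 hydroxy spirolactone (6S)-9-hydroxy-1,1,7-trimethyl-2-oxaspiro[5.5]undec-7-en-3-one, via diol ester 6 (not isolated)
Conditions: MeLi, CeCl3, THF, −78 °C; then PPTS, PhMe, 60 °C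
Reagents that add atoms: methylcerium dichloride, made in the flask from MeLi and CeCl3 (C[Ce](Cl)Cl)
Why: Organocerium 1,2-addition to the hindered methyl ketone (little enolisation, ester spared at low temperature) followed by acid-catalysed lactonisation of the tertiary alcohol onto the methyl ester closes the six-membered lactone; no stereocentre is formed.

Step 5
Reactants: 7 hydroxy spirolactone
Product: 8 allylic methyl carbonate methyl (6S)-1,1,7-trimethyl-3-oxo-2-oxaspiro[5.5]undec-7-en-9-yl carbonate
Conditions: ClCO2Me, pyridine, DMAP (cat.), CH2Cl2, 0 °C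
Reagents that add atoms: methyl chloroformate (COC(=O)Cl)
Why: Acylation of the secondary allylic alcohol with a chloroformate (carbonate formation) provides the leaving group for palladium.

Step 6
Reactants: 8 allylic methyl carbonate
Product: 9 β,γ-unsaturated ester methyl (6S)-1,1,7-trimethyl-3-oxo-2-oxaspiro[5.5]undec-7-ene-9-carboxylate (both epimers at the ester carbon)
Conditions: Pd(OAc)2 (5 mol%), PPh3, CO (30 atm), MeOH, 50 °C
Reagents that add atoms: carbon monoxide ([C-]#[O+])
Why: Tsuji decarboxylative carbonylation of an allylic carbonate: zerovalent palladium ionises the carbonate, CO inserts at the less hindered secondary terminus of the π-allyl complex and the released methoxide gives the β,γ-unsaturated methyl ester, whose new centre is an inconsequential mixture.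

Step 7
Reactants: 9 β,γ-unsaturated ester
Product: 10 epoxy ester (oxirane oxygen on the ring face of the lactone CH2 arm)
Conditions: mCPBA, NaHCO3, CH2Cl2, 0 °C
Reagents that add atoms: mCPBA (O=C(OO)c1cccc(Cl)c1)
Why: Prilezhaev epoxidation of the only electron-rich alkene; the peracid should approach anti to the C(CH3)2–O carbon of the spiro lactone (the CH2 arm is the smaller neighbour), which sets the configuration of the future tertiary carbinol.

Step 8
Reactants: 10 epoxy ester
Product: 11 hydroxy enoate methyl (6S,7R)-7-hydroxy-1,1,7-trimethyl-3-oxo-2-oxaspiro[5.5]undec-8-ene-9-carboxylate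
Conditions: DBU, THF, 50 °C
Reagents that add atoms: none
Why: Base-induced E1cB opening of a β,γ-epoxy ester to the γ-hydroxy-α,β-unsaturated ester; both ester epimers converge and the C–O stereocentre is untouched.

Step 9
Reactants: 11 hydroxy enoate
Product: 12 bromoketal (1-bromo-2-methoxypropan-2-yl ether of 11)
Conditions: 2-methoxypropene, NBS, CH2Cl2, −40 °C
Reagents that add atoms: 2-methoxypropene (COC(C)=C); N-bromosuccinimide (O=C1CCC(=O)N1Br)
Why: Bromoetherification of the enol ether by the tertiary alcohol (mixed bromoketal formation) installs the Ueno–Stork radical precursor; the ketal carbon is a mixture that step 12 removes.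

Step 10
Reactants: 12 bromoketal
Product: 13 tricyclic ketal ester
Conditions: tributyl(2-methylallyl)stannane, AIBN, PhH, 80 °C
Reagents that add atoms: tributyl(2-methylallyl)stannane (CCCC[Sn](CCCC)(CCCC)CC(C)=C)
Why: Ueno–Stork 5-exo-trig radical cyclisation onto the β-carbon of the enoate followed by Keck allyl transfer to the α-ester radical: the short O–C–C tether can only deliver the CH2 cis to the tertiary oxygen, and the stannane adds to the radical on the face opposite this new ring, which sets the quaternary carbon.

Step 11
Reactants: 13 tricyclic ketal ester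
Product: 14 chain-extended ketal diester (E/Z mixture)
Conditions: methyl but-3-enoate (excess), second-generation Grubbs catalyst (5 mol%), CH2Cl2, 40 °C
Reagents that add atoms: methyl but-3-enoate (COC(=O)CC=C)
Why: Olefin cross-metathesis of the 1,1-disubstituted alkene with a terminal alkene appends the CH2CO2Me unit; the E/Z mixture is acceptable because step 14 equilibrates it.

Step 12
Reactants: 14 chain-extended ketal diester
Product: 16 bridged lactone ketone, via hydroxy keto diester 15 (not isolated)
Conditions: TsOH·H2O (cat.), acetone–H2O, 40 °C; then TsOH (cat.), PhMe, 80 °C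
Reagents that add atoms: water (O)
Why: Acid hydrolysis of the cyclic ketal frees the methyl ketone and the tertiary alcohol, which stands syn-axial to the quaternary ester and transesterifies to a bridged γ-lactone, a temporary ring that keeps the alcohol from closing back onto the ketone as a hemiketal.

Step 13
Reactants: 16 bridged lactone ketone
Product: 17 benzyl enol ether (E/Z mixture)
Conditions: BnOCH2PPh3Cl, KN(SiMe3)2, THF, −78 → 0 °C
Reagents that add atoms: (benzyloxymethyl)triphenylphosphonium chloride ([Cl-].C(OCc1ccccc1)[P+](c1ccccc1)(c1ccccc1)c1ccccc1)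
Why: Wittig alkoxymethylenation of the unhindered methyl ketone gives the benzyl enol ether as an E/Z mixture, which the key step and step 19 make irrelevant.

Step 14
Reactants: 17 benzyl enol ether
Product: 20 silyl ether dienyl triflate, via spiro β-keto ester enolate 18 (not isolated), via hydroxy dienyl triflate 19 (not isolated)
Conditions: KOt-Bu (1.1 equiv), THF–t-BuOH, 0 → 25 °C; PhNTf2, 0 °C; then N-(trimethylsilyl)imidazole, 25 °C
Reagents that add atoms: N-phenylbis(trifluoromethanesulfonimide) (O=S(=O)(N(c1ccccc1)S(=O)(=O)C(F)(F)F)C(F)(F)F); N-(trimethylsilyl)imidazole (C[Si](C)(C)n1ccnc1)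
Why: Dieckmann cyclisation of the ester dienolate onto the strained lactone carbonyl (6-exo-trig; the E and Z alkenes interconvert through the conjugated ester under the alkoxide and only the Z form can close) gives the extended enolate, which is O-triflated (enol triflate formation), and the liberated tertiary alcohol is capped as its silyl ether so that it cannot add back to the activated alkene.

Step 15
Reactants: 20 silyl ether dienyl triflate
Product: 22 spiro diene butenolide, via hydroxymethyl diene ester 21 (not isolated)
Conditions: Bu3SnCH2OH, Pd(PPh3)4 (10 mol%), LiCl, dioxane, 70 °C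
Reagents that add atoms: (tributylstannyl)methanol (CCCC[Sn](CCCC)(CCCC)CO)
Why: Stille coupling of the β-triflyloxy enoate with (tributylstannyl)methanol, after which the hydroxymethyl group lactonises spontaneously onto the cis ester to close the butenolide.

Step 16
Reactants: 22 spiro diene butenolide
Product: 23 cycloadduct (mixture at the benzyloxy carbon)
Conditions: PhMe (0.005 M), BHT (cat.), 120 °C, sealed tube
Reagents that add atoms: none
Why: On heating, the 2-acyl-1,3-diene of the cyclohexadiene and the tethered enol ether should undergo a concerted but asynchronous inverse-electron-demand [4+2] cycloaddition, in which the nucleophilic C(CH3) carbon of the enol ether bonds first to the electrophilic β-carbon of the butenolide and the alkoxy carbon then closes onto the methyl-bearing diene terminus. The closest known reaction type is the intramolecular Diels–Alder reaction of 5-alkenylcyclohexa-1,3-dienes that gives tricyclo[4.3.1.0(3,7)]decenes (isotwistenes), together with the cycloadditions of 2-alkoxycarbonyl dienes with enol ethers. The cyclopentane closes in the fused mode through the two-atom tether (the diene terminus next to the spiro carbon is the only one the chain can reach), and the cyclohexene is the ring of the cycloaddition itself, which completes the bicyclo[2.2.2]octene. The three new fixed stereocentres (both bridgeheads and the quaternary C(CH3) beside the ether carbon) are dictated by the tether: the dienophile can only add to the diene face that carries the ring methine, and its CH2 arm must lie in the five-membered ring, so the methyl group is forced outward; the ether carbon forms as a mixture from either enol ether isomer and is erased in step 19. The step needs regioselectivity and must outrun dimerisation of the diene, which is secured by the tether, by the matched polarity of the two components, by the quaternary spiro carbon that blocks aromatisation and by high dilution.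

Step 17
Reactants: 23 cycloadduct
Product: 25 unsaturated lactone benzyl ether, via phenylselanyl lactone 24 (not isolated)
Conditions: LiN(iPr)2, THF, −78 °C; PhSeBr; then mCPBA, CH2Cl2, −78 °C; iPr2NH, 25 °C
Reagents that add atoms: none
Why: α-Selenenylation of the lactone enolate and selenoxide syn-elimination (Reich–Sharpless dehydrogenation): the saturated lactone holds the only enolisable C–H of 23, so the double bond can only form in conjugation with that carbonyl.

Step 18
Reactants: 25 unsaturated lactone benzyl ether
Product: 26 diol (mixture at the secondary carbinol)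
Conditions: BCl3, C6HMe5, CH2Cl2, −78 → −40 °C; aqueous work-up
Reagents that add atoms: none
Why: Lewis-acid debenzylation with a cation scavenger (BCl3/pentamethylbenzene), under which the tertiary silyl ether is lost as well, while alkenes and lactones are spared.

Step 19
Reactants: 26 diol
Product: 27 andibenin B
Conditions: Dess–Martin periodinane, NaHCO3, CH2Cl2, 25 °C
Reagents that add atoms: none
Why: Dess–Martin oxidation of the hindered secondary alcohol to the non-enolisable ketone, which removes the mixed carbinol centre and leaves the tertiary alcohol untouched.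

**Compound list**
1 | methyl 4-acetyl-5-oxohexanoate | COC(=O)CCC(C(C)=O)C(C)=O | starting material
2 | but-3-en-2-one (methyl vinyl ketone) | CC(=O)C=C | starting material
3 | methyl 4,4-diacetyl-7-oxooctanoate | COC(=O)CCC(C(C)=O)(C(C)=O)CCC(C)=O | intermediate
4 | methyl 3-[(1S)-1-acetyl-2-methyl-4-oxocyclohex-2-en-1-yl]propanoate | COC(=O)CC[C@@]1(C(C)=O)CCC(=O)C=C1C | intermediate
5 | methyl 3-[(1S)-1-acetyl-4-hydroxy-2-methylcyclohex-2-en-1-yl]propanoate, both carbinol epimers | COC(=O)CC[C@@]1(C(C)=O)CCC(O)C=C1C | intermediate
6 | diol ester: methyl 3-[(1S)-4-hydroxy-1-(2-hydroxypropan-2-yl)-2-methylcyclohex-2-en-1-yl]propanoate | COC(=O)CC[C@@]1(C(C)(C)O)CCC(O)C=C1C | intermediate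
7 | hydroxy spirolactone: (6S)-9-hydroxy-1,1,7-trimethyl-2-oxaspiro[5.5]undec-7-en-3-one, both carbinol epimers | CC1(C)OC(=O)CC[C@]12CCC(O)C=C2C | intermediate
8 | allylic methyl carbonate: methyl (6S)-1,1,7-trimethyl-3-oxo-2-oxaspiro[5.5]undec-7-en-9-yl carbonate | CC1(C)OC(=O)CC[C@]12CCC(OC(=O)OC)C=C2C | intermediate
9 | β,γ-unsaturated ester: methyl (6S)-1,1,7-trimethyl-3-oxo-2-oxaspiro[5.5]undec-7-ene-9-carboxylate, both epimers at the ester carbon | CC1(C)OC(=O)CC[C@]12CCC(C(=O)OC)C=C2C | intermediate
10 | epoxy ester: 7,8-epoxide of 9, oxirane oxygen on the face of the lactone CH2 arm, anti to the C(CH3)2–O carbon | CC1(C)OC(=O)CC[C@]12CCC(C(=O)OC)[C@H]3O[C@@]23C | intermediate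
11 | hydroxy enoate: methyl (6S,7R)-7-hydroxy-1,1,7-trimethyl-3-oxo-2-oxaspiro[5.5]undec-8-ene-9-carboxylate | CC1(C)OC(=O)CC[C@]12CCC(C(=O)OC)=C[C@@]2(C)O | intermediate
12 | bromoketal: 1-bromo-2-methoxypropan-2-yl ether of 11, mixture at the ketal carbon | CC1(C)OC(=O)CC[C@]12CCC(C(=O)OC)=C[C@@]2(C)OC(C)(OC)CBr | intermediate
13 | tricyclic ketal ester: 2-methoxy-2-methyltetrahydrofuran cis-fused to the cyclohexane through the carbinol oxygen and the new CH2; the quaternary carbon carries CO2Me cis and 2-methylallyl trans to that CH2 | CC1(C)OC(=O)CC[C@]12CC[C@@](CC(C)=C)(C(=O)OC)[C@H]3CC(C)(OC)O[C@@]23C | intermediate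
14 | chain-extended ketal diester: 13 with the 2-methylallyl group turned into CH2C(CH3)=CHCH2CO2Me, E/Z mixture | CC1(C)OC(=O)CC[C@]12CC[C@@](CC(C)=CCC(=O)OC)(C(=O)OC)[C@H]3CC(C)(OC)O[C@@]23C | intermediate
15 | hydroxy keto diester: ring-opened form of 14 with free tertiary alcohol and 2-oxopropyl group | CC1(C)OC(=O)CC[C@]12CC[C@@](CC(C)=CCC(=O)OC)(C(=O)OC)[C@@H](CC(C)=O)[C@@]2(C)O | intermediate
16 | bridged lactone ketone: γ-lactone between the tertiary oxygen and the quaternary carboxyl; 2-oxopropyl group cis to the lactone bridge | CC1(C)OC(=O)CC[C@]12CC[C@@]3(CC(C)=CCC(=O)OC)C(=O)O[C@]2(C)[C@@H]3CC(C)=O | intermediate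
17 | benzyl enol ether: 16 with the ketone turned into C(CH3)=CH–OBn, E/Z mixture | CC1(C)OC(=O)CC[C@]12CC[C@@]3(CC(C)=CCC(=O)OC)C(=O)O[C@]2(C)[C@@H]3CC(C)=COCc1ccccc1 | intermediate
18 | spiro β-keto ester (present as its potassium enolate): new cyclohexenone ring spiro to the cyclohexane, free tertiary alcohol | CC1(C)OC(=O)CC[C@]12CC[C@]3(CC(C)=CC(C(=O)OC)C3=O)[C@@H](CC(C)=COCc3ccccc3)[C@@]2(C)O | intermediate
19 | hydroxy dienyl triflate: enol triflate of 18 | CC1(C)OC(=O)CC[C@]12CC[C@]3(CC(C)=CC(C(=O)OC)=C3OS(=O)(=O)C(F)(F)F)[C@@H](CC(C)=COCc3ccccc3)[C@@]2(C)O | intermediate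
20 | silyl ether dienyl triflate: trimethylsilyl ether of 19 | CC1(C)OC(=O)CC[C@]12CC[C@]3(CC(C)=CC(C(=O)OC)=C3OS(=O)(=O)C(F)(F)F)[C@@H](CC(C)=COCc3ccccc3)[C@@]2(C)O[Si](C)(C)C | intermediate
21 | hydroxymethyl diene ester: 20 with CH2OH in place of the triflate | CC1(C)OC(=O)CC[C@]12CC[C@]3(CC(C)=CC(C(=O)OC)=C3CO)[C@@H](CC(C)=COCc3ccccc3)[C@@]2(C)O[Si](C)(C)C | intermediate
22 | spiro diene butenolide: 4,5-dihydroisobenzofuran-1(3H)-one spiro-fused to the cyclohexane, enol ether side chain on the neighbouring methine cis to the butenolide carbon | CC1(C)OC(=O)CC[C@]12CC[C@]3(CC(C)=CC4=C3COC4=O)[C@@H](CC(C)=COCc3ccccc3)[C@@]2(C)O[Si](C)(C)C | intermediate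
23 | cycloadduct: 7,8-dihydroandibenin B skeleton with OBn (both epimers) in place of the ketone oxygen and OSiMe3 on the tertiary carbinol | CC1(C)OC(=O)CC[C@]12CC[C@@]13C[C@@]4(C)C=C5C(=O)OC[C@]51[C@@](C)(C[C@H]3[C@@]2(C)O[Si](C)(C)C)C4OCc1ccccc1 | intermediate
24 | phenylselanyl lactone: 23 with SePh α to the δ-lactone carbonyl | CC1(C)OC(=O)C([Se]c2ccccc2)C[C@]12CC[C@@]13C[C@@]4(C)C=C5C(=O)OC[C@]51[C@@](C)(C[C@H]3[C@@]2(C)O[Si](C)(C)C)C4OCc1ccccc1 | intermediate
25 | unsaturated lactone benzyl ether: 23 with the α,β-unsaturated δ-lactone | CC1(C)OC(=O)C=C[C@]12CC[C@@]13C[C@@]4(C)C=C5C(=O)OC[C@]51[C@@](C)(C[C@H]3[C@@]2(C)O[Si](C)(C)C)C4OCc1ccccc1 | intermediate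
26 | diol: andibenin B with CH–OH (both epimers) in place of the ketone | CC1(C)OC(=O)C=C[C@]12CC[C@@]13C[C@@]4(C)C=C5C(=O)OC[C@]51[C@@](C)(C[C@H]3[C@@]2(C)O)C4O | intermediate
27 | andibenin B | CC1(C)OC(=O)C=C[C@]12CC[C@@]13C[C@@]4(C)C=C5C(=O)OC[C@]51[C@@](C)(C[C@H]3[C@@]2(C)O)C4=O | target

Total step count: 19. Longest linear sequence: 19 steps (from 1).

**Steps most likely to fail**

Step 9. The tertiary alcohol of 11, flanked by the spiro quaternary carbon, may be too hindered to add to the tertiary oxocarbenium ion, so ketal formation stalls or reverts. Fallback, from 11 back to 16: ethyl vinyl ether and NBS give the less crowded ethyl bromoacetal F1. The same cyclisation with allyl transfer gives bicyclic acetal F2, and cross-metathesis as in step 11 gives chain-extended acetal F3. Aqueous acid gives lactol F4. MeTi(OiPr)3 adds chemoselectively to the open hydroxy aldehyde, and acid lactonisation gives bridged lactone alcohol F5. Dess–Martin oxidation of F5 gives 16. The side-chain methyl group is thus introduced by carbonyl addition instead of with the ketal.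

Step 11. Metathesis of the neopentyl 1,1-disubstituted alkene may be slow, with catalyst decay and homodimerisation of the partner taking over. Fallback, from 13 back to 14: ozonolysis (O3; Me2S) of the 2-methylallyl group gives methyl ketone F6. A Wittig reaction with the ylide from (2-carboxyethyl)triphenylphosphonium bromide and NaN(SiMe3)2 gives β,γ-unsaturated acid F7 (either alkene geometry serves). Me3SiCHN2 then gives 14.

Step 16. The cycloaddition may stall at the first bond between two fully substituted carbons, so that decomposition of the diene competes. Fallback, from 22 back to 27: mild aqueous acid cleaves the enol ether and the silyl ether to give aldehyde F8. Catalytic KOt-Bu in t-BuOH then effects an intramolecular Michael addition of the aldehyde enolate to the butenolide, followed by vinylogous aldol closure of the resulting dienolate onto the aldehyde. This is the stepwise polar version of the same ring closure and gives saturated-lactone diol F9. Dess–Martin oxidation gives dihydro ketone F10, and selenoxide dehydrogenation as in step 17 (two equivalents of base) gives 27.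

Further compounds
F1 | step 9 | ethyl bromoacetal (2-bromo-1-ethoxyethyl ether of 11) | CC1(C)OC(=O)CC[C@]12CCC(C(=O)OC)=C[C@@]2(C)OC(OCC)CBr
F2 | step 9 | bicyclic acetal (2-ethoxytetrahydrofuran analogue of 13) | CC1(C)OC(=O)CC[C@]12CC[C@@](CC(C)=C)(C(=O)OC)[C@H]3CC(OCC)O[C@@]23C
F3 | step 9 | chain-extended acetal (2-ethoxytetrahydrofuran analogue of 14) | CC1(C)OC(=O)CC[C@]12CC[C@@](CC(C)=CCC(=O)OC)(C(=O)OC)[C@H]3CC(OCC)O[C@@]23C
F4 | step 9 | lactol | CC1(C)OC(=O)CC[C@]12CC[C@@](CC(C)=CCC(=O)OC)(C(=O)OC)[C@H]3CC(O)O[C@@]23C
F5 | step 9 | bridged lactone alcohol (2-hydroxypropyl analogue of 16) | CC1(C)OC(=O)CC[C@]12CC[C@@]3(CC(C)=CCC(=O)OC)C(=O)O[C@]2(C)[C@@H]3CC(C)O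
F6 | step 11 | methyl ketone (2-oxopropyl analogue of 13) | CC1(C)OC(=O)CC[C@]12CC[C@@](CC(C)=O)(C(=O)OC)[C@H]3CC(C)(OC)O[C@@]23C
F7 | step 11 | β,γ-unsaturated acid (free acid of 14) | CC1(C)OC(=O)CC[C@]12CC[C@@](CC(C)=CCC(=O)O)(C(=O)OC)[C@H]3CC(C)(OC)O[C@@]23C
F8 | step 16 | aldehyde (free tertiary alcohol, 2-methyl-3-oxopropyl side chain) | CC1(C)OC(=O)CC[C@]12CC[C@]3(CC(C)=CC4=C3COC4=O)[C@@H](CC(C)C=O)[C@@]2(C)O
F9 | step 16 | saturated-lactone diol (7,8-dihydro form of 26) | CC1(C)OC(=O)CC[C@]12CC[C@@]13C[C@@]4(C)C=C5C(=O)OC[C@]51[C@@](C)(C[C@H]3[C@@]2(C)O)C4O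
F10 | step 16 | dihydro ketone (7,8-dihydroandibenin B) | CC1(C)OC(=O)CC[C@]12CC[C@@]13C[C@@]4(C)C=C5C(=O)OC[C@]51[C@@](C)(C[C@H]3[C@@]2(C)O)C4=O
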